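**Retrosynthetic overview**

1. Drimane numbering is used (ring A: C1–C5 and C10; ring B: C5–C10; C11 on C9, C12 on C8). The C11–O aryl ether is cut last (Mitsunobu reaction with 7-hydroxycoumarin), and the 2,3-diol travels as a trans-fused acetonide.
2. Ring B is a cyclohexene in which the two-carbon unit C8(–C12)–C9(–C11) bridges C7 and the quaternary C10. With the alkene moved from C7=C8 to C8=C9 and C11 raised to an ester, ring B is the Diels–Alder adduct of the ring-A diene C7=C6–C5=C10 and methyl but-2-ynoate (bonds C7–C8 and C9–C10).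
3. After the cycloaddition, C5 is set by hydrogenation anti to the C10 methyl, C9 by kinetic protonation of the ester dienolate, and the alkene is moved to C7=C8 by cobalt-hydride isomerization.
4. Ring A comes from 2,6-dimethylphenol: methylative dearomatization, one catalytic asymmetric epoxidation (sets C3), anti hydrolysis (sets C2), acetonide, enol triflate, vinyl Stille coupling.
5. Ring order: A (from the arene), then B (cycloaddition), then the intact coumarin at the end; every stereocenter is relayed from the single catalytic step through the conformationally locked acetonide.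

Key step: step 7

Remark: the sense of induction in step 2 is assigned by analogy with 2,2-dimethylchromene; if it proved opposite, the (S,S)-catalyst would be taken.

**Route**

Step 1
Reactants: 1 2,6-dimethylphenol; 2 iodomethane
Product: 3 2,6,6-trimethylcyclohexa-2,4-dien-1-one
Conditions: NaH, PhMe, 0 °C → rt; then MeI, sealed vessel, 80 °C
Reagents that add atoms: iodomethane, CI
Why: Ortho C-methylation of the sodium phenoxide in a non-polar solvent (alkylative dearomatization) should give the 6,6-disubstituted 2,4-dienone, which cannot rearomatize, with O-methylation to the anisole as the expected side path; no stereocenter is formed.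

Step 2
Reactants: 3 2,6,6-trimethylcyclohexa-2,4-dien-1-one; 4 sodium hypochlorite
Product: 5 (4R,5S)-4,5-epoxy-2,6,6-trimethylcyclohex-2-en-1-one
Conditions: (R,R)-(salen)MnCl (salen = N,N'-bis(3,5-di-tert-butylsalicylidene)cyclohexane-1,2-diaminate, trivalent manganese; 5 mol %), 4-phenylpyridine N-oxide (20 mol %), aq. NaOCl (pH 11.3), CH2Cl2, 0 °C
Reagents that add atoms: sodium hypochlorite, [Na+].[O-]Cl
Why: Jacobsen–Katsuki epoxidation: the electrophilic oxo-manganese species should attack only the cis-disubstituted C4=C5 bond, which is conjugated to C2=C3 and flanked by CMe2 as in 2,2-dimethylchromene, so the (R,R)-catalyst should give the (4R,5S)-epoxide, whose C5–O bond becomes the C3–O bond of the target.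

Step 3
Reactants: 5 (4R,5S)-4,5-epoxy-2,6,6-trimethylcyclohex-2-en-1-one; 6 water
Product: 7 (4S,5S)-4,5-dihydroxy-2,6,6-trimethylcyclohex-2-en-1-one
Conditions: HClO4 (cat.), THF–H2O (3:1), 0 °C → rt
Reagents that add atoms: water, O
Why: Acid-catalysed epoxide hydrolysis: water should open the protonated epoxide by anti attack at the allylic C4 (C5 is neopentyl), inverting C4 and leaving C5 untouched, which gives the trans-(4S,5S)-diol.

Step 4
Reactants: 7 (4S,5S)-4,5-dihydroxy-2,6,6-trimethylcyclohex-2-en-1-one; 8 2-methoxypropene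
Product: 9 (4S,5S)-4,5-(isopropylidenedioxy)-2,6,6-trimethylcyclohex-2-en-1-one
Conditions: 2-methoxypropene, PPTS (cat.), CH2Cl2, 0 °C → rt
Reagents that add atoms: 2-methoxypropene, COC(C)=C
Why: Kinetic acetalization with an enol ether under mild acid should close the trans-fused dioxolane on the diequatorial diol without touching the stereocenters, and it masks the β-hydroxy ketone against retro-aldol cleavage in the basic steps that follow.

Step 5
Reactants: 9 (4S,5S)-4,5-(isopropylidenedioxy)-2,6,6-trimethylcyclohex-2-en-1-one; 10 N-phenylbis(trifluoromethanesulfonimide)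
Product: 12 (4S,5S)-4,5-(isopropylidenedioxy)-2,6,6-trimethylcyclohex-1-en-1-yl trifluoromethanesulfonate, via lithium enolate 11 (not isolated)
Conditions: LiBH(s-Bu)3 (L-Selectride), THF, −78 °C; then PhNTf2, −78 °C → rt
Reagents that add atoms: N-phenylbis(trifluoromethanesulfonimide), O=S(=O)(N(c1ccccc1)S(=O)(=O)C(F)(F)F)C(F)(F)F
Why: Conjugate hydride reduction of the β-unsubstituted enone by the bulky borohydride (the carbonyl is shielded by CMe2) should give the tetrasubstituted lithium enolate regiospecifically, which is trapped on oxygen (enolate O-triflation); the acetonide oxygen is γ to the enolate carbon and cannot be eliminated, and no stereocenter is formed.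

Step 6
Reactants: 12 (4S,5S)-4,5-(isopropylidenedioxy)-2,6,6-trimethylcyclohex-1-en-1-yl trifluoromethanesulfonate; 13 tributyl(vinyl)stannane
Product: 14 (4S,5S)-4,5-(isopropylidenedioxy)-2,6,6-trimethyl-1-vinylcyclohex-1-ene
Conditions: CH2=CHSnBu3, Pd(PPh3)4 (5 mol %), LiCl, THF, 65 °C
Reagents that add atoms: tributyl(vinyl)stannane, C=C[Sn](CCCC)(CCCC)CCCC
Why: Stille coupling: oxidative addition of the enol triflate to zerovalent palladium, chloride-assisted transmetalation of the vinyl group and reductive elimination should give the 1,3-diene with the stereocenters untouched.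

Step 7
Reactants: 14 (4S,5S)-4,5-(isopropylidenedioxy)-2,6,6-trimethyl-1-vinylcyclohex-1-ene; 15 methyl but-2-ynoate
Product: 16 methyl (2S,3S,10R)-2,3-(isopropylidenedioxy)drima-5,8-dien-11-oate
Conditions: 15 (5 equiv), BHT (cat.), neat, sealed tube, 140 °C
Reagents that add atoms: methyl but-2-ynoate, CC#CC(=O)OC
Why: Thermal normal-electron-demand [4+2] cycloaddition in which the s-cis diene C7=C6–C5=C10 of 14 adds to the ynoate through an asynchronous transition state, the unhindered C7 terminus (largest HOMO coefficient) bonding ahead to the β-carbon C8 and the ester-bearing C9 closing onto C10; the closest known reaction type is the Diels–Alder reaction of 2,6,6-trimethyl-1-vinylcyclohexenes with acetylenic esters, the classical entry to drimanes. Ring B is closed by intermolecular two-bond cycloaddition (C7–C8 and C9–C10 formed together), giving a cyclohexa-1,4-diene with C5=C6 and C8=C9 double bonds. The only new stereocenter, quaternary C10, is controlled by the trans-fused dioxolane, which freezes ring A in the half-chair with both oxygens equatorial and places one C4 methyl pseudoaxial on the face of the C3–O bond, so the dienophile should add to the opposite face and ring A relaxes directly to the chair with the C10 methyl axial and cis to O3 (10R). The step needs regioselectivity (ester carbon to C10), secured by the donor-substituted C10 terminus and the low steric demand at C7, and facial selectivity, secured by the conformational lock; excess ynoate and a radical inhibitor keep the temperature low enough to avoid a [1,5]-hydrogen shift in the diene.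

Step 8
Reactants: 16 methyl (2S,3S,10R)-2,3-(isopropylidenedioxy)drima-5,8-dien-11-oate
Product: 17 methyl (2S,3S,5S,10R)-2,3-(isopropylidenedioxy)drim-8-en-11-oate
Conditions: H2 (3 atm), 10% Pd/C, EtOAc, rt
Reagents that add atoms: none
Why: Heterogeneous hydrogenation should reduce the trisubstituted C5=C6 bond and leave the tetrasubstituted, ester-conjugated C8=C9 bond, with hydrogen delivered to the face opposite the axial C10 and C4 methyl groups, which sets C5 (5S) and the trans ring fusion.

Step 9
Reactants: 17 methyl (2S,3S,5S,10R)-2,3-(isopropylidenedioxy)drim-8-en-11-oate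
Product: 19 methyl (2S,3S,5S,9R,10R)-2,3-(isopropylidenedioxy)drim-8(12)-en-11-oate, via lithium dienolate 18 (not isolated)
Conditions: LDA, THF–DMPU, −78 °C; then AcOH, −78 °C
Reagents that add atoms: none
Why: Deconjugative protonation: LDA should deprotonate the C12 methyl, which is cis to the ester, and kinetic α-protonation of the dienolate at C9 from the face opposite the axial C10 methyl should set C9 (9R, ester equatorial) and leave the exocyclic alkene; any C7=C8 ester from deprotonation at C7 has the same C9 configuration and converges in step 11.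

Step 10
Reactants: 19 methyl (2S,3S,5S,9R,10R)-2,3-(isopropylidenedioxy)drim-8(12)-en-11-oate
Product: 20 (2S,3S,5S,9R,10R)-2,3-(isopropylidenedioxy)drim-8(12)-en-11-ol
Conditions: LiAlH4, Et2O, 0 °C
Reagents that add atoms: none
Why: Hydride reduction of the ester to the primary alcohol removes the acidity of C9–H and so secures its configuration; the acetonide and the alkene are inert to LiAlH4.

Step 11
Reactants: 20 (2S,3S,5S,9R,10R)-2,3-(isopropylidenedioxy)drim-8(12)-en-11-ol
Product: 21 (2S,3S,5S,9R,10R)-2,3-(isopropylidenedioxy)drim-7-en-11-ol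
Conditions: (salen)CoCl (same salen ligand as in step 2, trivalent cobalt; 3 mol %), PhSiH3 (6 mol %), benzene, rt
Reagents that add atoms: none
Why: Cobalt-hydride hydrogen-atom-transfer isomerization: reversible hydrogen-atom addition to the 1,1-disubstituted alkene gives the tertiary C8 radical, and back-abstraction of the accessible C7–H rather than the hindered tertiary C9–H should give the trisubstituted C7=C8 alkene, which is inert to further isomerization; no stereocenter is touched.

Step 12
Reactants: 21 (2S,3S,5S,9R,10R)-2,3-(isopropylidenedioxy)drim-7-en-11-ol; 22 7-hydroxycoumarin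
Product: 23 7-[(2S,3S,5S,9R,10R)-2,3-(isopropylidenedioxy)drim-7-en-11-yloxy]-2H-chromen-2-one
Conditions: PPh3, DIAD, THF, 0 °C → rt
Reagents that add atoms: 7-hydroxycoumarin, O=c1ccc2ccc(O)cc2o1
Why: Mitsunobu etherification: the primary alkoxyphosphonium ion should be displaced by the acidic phenol at the non-stereogenic C11, and the acid-labile acetonide survives the near-neutral conditions.

Step 13
Reactants: 23 7-[(2S,3S,5S,9R,10R)-2,3-(isopropylidenedioxy)drim-7-en-11-yloxy]-2H-chromen-2-one
Product: 24 7-[(2S,3S,5S,9R,10R)-2,3-dihydroxydrim-7-en-11-yloxy]-2H-chromen-2-one (CNP0124364.1)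
Conditions: AcOH–H2O (4:1), 40 °C
Reagents that add atoms: none
Why: Acid hydrolysis of the strained trans-fused acetonide should free the 2,3-diol under conditions that leave the aryl ether, the coumarin lactone and the trisubstituted alkene untouched; no stereocenter is affected.

**Compound list**

1 | 2,6-dimethylphenol | Cc1cccc(C)c1O | starting material
2 | iodomethane | CI | starting material
3 | 2,6,6-trimethylcyclohexa-2,4-dien-1-one | CC1=CC=CC(C)(C)C1=O | intermediate
4 | sodium hypochlorite | [Na+].[O-]Cl | starting material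
5 | (4R,5S)-4,5-epoxy-2,6,6-trimethylcyclohex-2-en-1-one | O=C1C(C)(C)[C@@H]2O[C@@H]2C=C1C | intermediate
6 | water | O | starting material
7 | (4S,5S)-4,5-dihydroxy-2,6,6-trimethylcyclohex-2-en-1-one (trans-diol) | O=C1C(C)(C)[C@H](O)[C@@H](O)C=C1C | intermediate
8 | 2-methoxypropene | COC(C)=C | starting material
9 | (4S,5S)-4,5-(isopropylidenedioxy)-2,6,6-trimethylcyclohex-2-en-1-one (trans-fused acetonide of 7) | O=C1C(C)(C)[C@@H]2OC(C)(C)O[C@H]2C=C1C | intermediate
10 | N-phenylbis(trifluoromethanesulfonimide) | O=S(=O)(N(c1ccccc1)S(=O)(=O)C(F)(F)F)C(F)(F)F | starting material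
11 | lithium (4S,5S)-4,5-(isopropylidenedioxy)-2,6,6-trimethylcyclohex-1-en-1-olate | [Li+].[O-]C1=C(C)C[C@@H]2OC(C)(C)O[C@H]2C1(C)C | intermediate
12 | (4S,5S)-4,5-(isopropylidenedioxy)-2,6,6-trimethylcyclohex-1-en-1-yl trifluoromethanesulfonate | O=S(=O)(OC1=C(C)C[C@@H]2OC(C)(C)O[C@H]2C1(C)C)C(F)(F)F | intermediate
13 | tributyl(vinyl)stannane | C=C[Sn](CCCC)(CCCC)CCCC | starting material
14 | (4S,5S)-4,5-(isopropylidenedioxy)-2,6,6-trimethyl-1-vinylcyclohex-1-ene | C=CC1=C(C)C[C@@H]2OC(C)(C)O[C@H]2C1(C)C | intermediate
15 | methyl but-2-ynoate | CC#CC(=O)OC | starting material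
16 | methyl (2S,3S,10R)-2,3-(isopropylidenedioxy)drima-5,8-dien-11-oate | CC1=C(C(=O)OC)[C@]2(C)C[C@@H]3OC(C)(C)O[C@H]3C(C)(C)C2=CC1 | intermediate
17 | methyl (2S,3S,5S,10R)-2,3-(isopropylidenedioxy)drim-8-en-11-oate (trans-decalin) | CC1=C(C(=O)OC)[C@]2(C)C[C@@H]3OC(C)(C)O[C@H]3C(C)(C)[C@H]2CC1 | intermediate
18 | lithium dienolate of 17 (C9=C11 enolate, C8=C12 exocyclic alkene) | C=C1CC[C@@H]2C(C)(C)[C@@H]3OC(C)(C)O[C@H]3C[C@@]2(C)C1=C(OC)[O-].[Li+] | intermediate
19 | methyl (2S,3S,5S,9R,10R)-2,3-(isopropylidenedioxy)drim-8(12)-en-11-oate | C=C1CC[C@@H]2C(C)(C)[C@@H]3OC(C)(C)O[C@H]3C[C@@]2(C)[C@@H]1C(=O)OC | intermediate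
20 | (2S,3S,5S,9R,10R)-2,3-(isopropylidenedioxy)drim-8(12)-en-11-ol | C=C1CC[C@@H]2C(C)(C)[C@@H]3OC(C)(C)O[C@H]3C[C@@]2(C)[C@@H]1CO | intermediate
21 | (2S,3S,5S,9R,10R)-2,3-(isopropylidenedioxy)drim-7-en-11-ol | CC1=CC[C@@H]2C(C)(C)[C@@H]3OC(C)(C)O[C@H]3C[C@@]2(C)[C@@H]1CO | intermediate
22 | 7-hydroxycoumarin (umbelliferone) | O=c1ccc2ccc(O)cc2o1 | starting material
23 | 7-[(2S,3S,5S,9R,10R)-2,3-(isopropylidenedioxy)drim-7-en-11-yloxy]-2H-chromen-2-one | CC1=CC[C@@H]2C(C)(C)[C@@H]3OC(C)(C)O[C@H]3C[C@@]2(C)[C@@H]1COc1ccc2ccc(=O)oc2c1 | intermediate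
24 | 7-[(2S,3S,5S,9R,10R)-2,3-dihydroxydrim-7-en-11-yloxy]-2H-chromen-2-one (CNP0124364.1) | CC1=CC[C@@H]2C(C)(C)[C@H](O)[C@@H](O)C[C@@]2(C)[C@@H]1COc1ccc2ccc(=O)oc2c1 | target

**Totals**

Total step count: 13. Longest linear sequence: 13 steps (from 2,6-dimethylphenol).

**Steps most likely to fail, with fallbacks**

Step 7. The cycloaddition may be too slow at a temperature the diene tolerates, so that a [1,5]-hydrogen shift of the diene competes or facial selectivity erodes. Setting out from 14, the more electrophilic but-2-ynal (from but-2-yn-1-ol with MnO2) would be used as dienophile at 80 °C to give (2S,3S,10R)-2,3-(isopropylidenedioxy)drima-5,8-dien-11-al F1. Oxidation of the aldehyde (NaClO2, NaH2PO4, 2-methylbut-2-ene, t-BuOH–H2O) would give (2S,3S,10R)-2,3-(isopropylidenedioxy)drima-5,8-dien-11-oic acid F2, and methylation (MeI, K2CO3, DMF) comes back to the route at 16.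

Step 11. Hydrogen-atom back-transfer may take the tertiary C9–H and give the tetrasubstituted C8=C9 alkene, or the catalyst may not turn over. The alkene position would then be fixed by an allylsilane. Setting out from 12, Stille coupling with (E)-tributyl[2-(trimethylsilyl)vinyl]stannane (Pd(PPh3)4, LiCl, THF) would give (4S,5S)-4,5-(isopropylidenedioxy)-2,6,6-trimethyl-1-[(E)-2-(trimethylsilyl)vinyl]cyclohex-1-ene F3. Cycloaddition with 15 as in step 7 would give methyl (2S,3S,10R)-2,3-(isopropylidenedioxy)-7-(trimethylsilyl)drima-5,8-dien-11-oate F4 (C7 configuration immaterial). Hydrogenation as in step 8 would give methyl (2S,3S,5S,10R)-2,3-(isopropylidenedioxy)-7-(trimethylsilyl)drim-8-en-11-oate F5. Fluoride (Bu4NF, THF, then AcOH) should cleave the allylic C7–Si bond to the ring dienolate regiospecifically, and α-protonation at C9 should give methyl (2S,3S,5S,9R,10R)-2,3-(isopropylidenedioxy)drim-7-en-11-oate F6. Reduction with LiAlH4 comes back to the route at 21.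

Step 2. Oxygen transfer to the electron-poor dienone may be slow, or the enantioselection insufficient. Setting out from 3, epoxidation with dimethyldioxirane (acetone, 0 °C) would give racemic cis-4,5-epoxy-2,6,6-trimethylcyclohex-2-en-1-one F7. Acid hydrolysis as in step 3 would give racemic trans-4,5-dihydroxy-2,6,6-trimethylcyclohex-2-en-1-one F8. Lipase-catalysed acylation of the allylic hydroxyl (immobilized Candida antarctica lipase B, vinyl acetate, MTBE) should, by the usual enantiopreference of this enzyme for secondary alcohols, consume the unwanted enantiomer as (4R,5R)-4-acetoxy-5-hydroxy-2,6,6-trimethylcyclohex-2-en-1-one F9. The unreacted (4S,5S)-diol is separated and comes back to the route at 7.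

**Further compounds**

F1 | step 7 | (2S,3S,10R)-2,3-(isopropylidenedioxy)drima-5,8-dien-11-al | CC1=C(C=O)[C@]2(C)C[C@@H]3OC(C)(C)O[C@H]3C(C)(C)C2=CC1
F2 | step 7 | (2S,3S,10R)-2,3-(isopropylidenedioxy)drima-5,8-dien-11-oic acid | CC1=C(C(=O)O)[C@]2(C)C[C@@H]3OC(C)(C)O[C@H]3C(C)(C)C2=CC1
F3 | step 11 | (4S,5S)-4,5-(isopropylidenedioxy)-2,6,6-trimethyl-1-[(E)-2-(trimethylsilyl)vinyl]cyclohex-1-ene | C[Si](C)(C)/C=C/C1=C(C)C[C@@H]2OC(C)(C)O[C@H]2C1(C)C
F4 | step 11 | methyl (2S,3S,10R)-2,3-(isopropylidenedioxy)-7-(trimethylsilyl)drima-5,8-dien-11-oate | CC1=C(C(=O)OC)[C@]2(C)C[C@@H]3OC(C)(C)O[C@H]3C(C)(C)C2=CC1[Si](C)(C)C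
F5 | step 11 | methyl (2S,3S,5S,10R)-2,3-(isopropylidenedioxy)-7-(trimethylsilyl)drim-8-en-11-oate | CC1=C(C(=O)OC)[C@]2(C)C[C@@H]3OC(C)(C)O[C@H]3C(C)(C)[C@H]2CC1[Si](C)(C)C
F6 | step 11 | methyl (2S,3S,5S,9R,10R)-2,3-(isopropylidenedioxy)drim-7-en-11-oate | CC1=CC[C@@H]2C(C)(C)[C@@H]3OC(C)(C)O[C@H]3C[C@@]2(C)[C@@H]1C(=O)OC
F7 | step 2 | racemic cis-4,5-epoxy-2,6,6-trimethylcyclohex-2-en-1-one | O=C1C(C)(C)[C@@H]2O[C@@H]2C=C1C.O=C1C(C)(C)[C@H]2O[C@H]2C=C1C
F8 | step 2 | racemic trans-4,5-dihydroxy-2,6,6-trimethylcyclohex-2-en-1-one | O=C1C(C)(C)[C@H](O)[C@@H](O)C=C1C.O=C1C(C)(C)[C@@H](O)[C@H](O)C=C1C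
F9 | step 2 | (4R,5R)-4-acetoxy-5-hydroxy-2,6,6-trimethylcyclohex-2-en-1-one | O=C1C(C)(C)[C@@H](O)[C@H](OC(C)=O)C=C1C
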